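**Plan**

1. Rings: A = benzo ring (C3a–C7a), B = dihydrofuran ring (O1, C2, C3, C3a, C7a), C = aryl ring on C3, D = outer ring of the biaryl, E = phenoxy ring; the target is the cis-(2R,3S) isomer.
2. Retrosynthesis, in order: the three aryl–allyl bonds (to aryl bromides); the C2–H and C3–H bonds (to a benzofuran-2-carboxylic acid); O1–C7a and C2–C3 together (to a 2-fluorobenzophenone and methyl glycolate); the C3–ring C bond (aryllithium + aldehyde) and the ring A–O–ring E ether (SNAr).
3. Forward: rings A, C, D and E are bought as arenes; E is joined to A, then the C–D biaryl to C3; ring B is closed in step 7 and saturated in step 8; the allyl groups come last because step 8 is a hydrogenation.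
4. Enabling feature: C3 is a diarylmethine carbon between ring A (at C3a) and ring C, so it can be carried as a non-enolisable diaryl ketone that activates the neighbouring ring A carbon C7a (as C–F) for substitution and then accepts the C2 enolate; C2 carries the hydroxymethyl carbon, which as an ester makes C2–H acidic.
5. Stereochemistry: both centers arise in step 8 by syn addition of H2 to one face of C2=C3 (cis by syn addition, absolute sense from a chiral iridium catalyst bound to the C2 carboxylate); nothing epimerisable remains once the acid is reduced.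
6. Helpers removed later: ketone level at C3, C7a–F, C2 carboxyl, SEM on O7 (freed so that the C7 hydroxyl directs bromination to C4), MOM on the ring C/D phenols, bromides as placeholders for allyl (MOM = CH2OCH3, SEM = CH2OCH2CH2SiMe3).

Key step: step 7

Assumption: the facial sense of the iridium catalyst on this new substrate is set by the ligand, whose enantiomer is chosen to deliver the 2R,3S acid.

**Route**

Step 1
Reactants: 1 biphenyl-2,2'-diol
Product: 2 5,5'-dibromobiphenyl-2,2'-diol
Conditions: Br2 (2.0 equiv), CH2Cl2, 0 °C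
Reagents that add atoms: bromine, BrBr
Why: Electrophilic aromatic bromination, in which each hydroxyl directs to its free para position (C5 and C5') faster than to the ortho position, so two equivalents of bromine should stop at the 5,5'-dibromide.

Step 2
Reactants: 2 5,5'-dibromobiphenyl-2,2'-diol
Product: 3 5,5'-dibromo-2,2'-bis(methoxymethoxy)biphenyl
Conditions: NaH, MOMCl, THF–DMF, 0 °C to rt
Reagents that add atoms: chloromethyl methyl ether, COCCl
Why: O-Alkylation of the two phenoxides (Williamson-type acetal protection) should give MOM ethers that tolerate the organolithium, alkoxide, hydrogenation and borane steps and leave with acid at the end.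

Step 3
Reactants: 4 2,4-difluoro-3-hydroxybenzaldehyde
Product: 5 2,4-difluoro-3-{[2-(trimethylsilyl)ethoxy]methoxy}benzaldehyde
Conditions: SEMCl, i-Pr2NEt, CH2Cl2, 0 °C to rt
Reagents that add atoms: 2-(trimethylsilyl)ethoxymethyl chloride, C[Si](C)(C)CCOCCl
Why: O-Alkylation of the acidic phenol should mask the future C7 hydroxyl as a base-stable SEM acetal that fluoride can later remove without touching the MOM ethers.

Step 4
Reactants: 5 2,4-difluoro-3-{[2-(trimethylsilyl)ethoxy]methoxy}benzaldehyde; 6 4-bromophenol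
Product: 7 4-(4-bromophenoxy)-2-fluoro-3-{[2-(trimethylsilyl)ethoxy]methoxy}benzaldehyde
Conditions: K2CO3, DMF, 60 °C
Reagents that add atoms: none
Why: Nucleophilic aromatic substitution (SNAr), in which the phenoxide should displace the fluorine para to the formyl group because the ortho fluorine, although also activated, is wedged between CHO and OSEM.

Step 5
Reactants: 3 5,5'-dibromo-2,2'-bis(methoxymethoxy)biphenyl; 7 4-(4-bromophenoxy)-2-fluoro-3-{[2-(trimethylsilyl)ethoxy]methoxy}benzaldehyde
Product: 9 [4-(4-bromophenoxy)-2-fluoro-3-{[2-(trimethylsilyl)ethoxy]methoxy}phenyl][5'-bromo-2',6-bis(methoxymethoxy)biphenyl-3-yl]methanol (racemic), via biaryllithium 8 (not isolated)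
Conditions: 3, n-BuLi (1.0 equiv), THF, −78 °C; then 7, −78 °C; NH4Cl (aq)
Reagents that add atoms: none
Why: Bromine–lithium exchange of one of the two equivalent bromides followed by 1,2-addition of the aryllithium to the aldehyde, which should be faster than exchange with the remaining aryl bromides; the carbinol center is racemic and is erased in step 6.

Step 6
Reactants: 9 the diarylmethanol of step 5
Product: 10 [4-(4-bromophenoxy)-2-fluoro-3-{[2-(trimethylsilyl)ethoxy]methoxy}phenyl][5'-bromo-2',6-bis(methoxymethoxy)biphenyl-3-yl]methanone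
Conditions: Dess–Martin periodinane, CH2Cl2, rt
Reagents that add atoms: none
Why: Dess–Martin oxidation of a secondary diaryl carbinol to the diaryl ketone, mild enough for the acetals and the aryl bromides, puts C3 at the oxidation level that the key step needs.

Step 7
Reactants: 10 the 2-fluorobenzophenone of step 6; 11 methyl glycolate
Product: 15 6-(4-bromophenoxy)-3-[5'-bromo-2',6-bis(methoxymethoxy)biphenyl-3-yl]-7-{[2-(trimethylsilyl)ethoxy]methoxy}-1-benzofuran-2-carboxylic acid, via aryl ether 12 (not isolated), via aldol adduct 13 (not isolated), via methyl ester 14 (not isolated)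
Conditions: KOt-Bu (2.5 equiv), THF–DMF, 0 to 60 °C; then LiOH, H2O–MeOH, 50 °C; 1 M HCl to pH 4
Reagents that add atoms: lithium hydroxide, [Li+].[OH-]
Why: The potassium alkoxide of 11 adds to C7a of ring A and expels fluoride by addition–elimination (SNAr), the Meisenheimer adduct being stabilised by the ortho C3 carbonyl, to give aryl ether 12 (O1–C7a bond); a second equivalent of base forms the ester enolate at C2, which adds to the ketone carbon C3 (C2–C3 bond) to give 13, and E1cB loss of water aromatises ring B to 14 before hydroxide cleaves the ester. The closest known reaction type is the base-mediated annulation of ortho-fluoroaryl ketones or nitriles with glycolate and thioglycolate esters to benzofuran- and benzothiophene-2-carboxylates (SNAr then aldol condensation, a Rap–Stoermer-type benzofuran synthesis). Ring B closes in the aldol event by a 5-exo-trig attack of the C2 enolate on the exocyclic C3=O. No stereocenter is formed here, since C2 and C3 leave the step as sp2 carbons; both are set together in step 8. The step needs substitution at C7a only and a single enolisable partner: the one fluorine left is the one ortho to the ketone, the two aryl bromides are not activated for SNAr, the diaryl ketone has no α-hydrogen so only the glycolate can form an enolate, and the SEM and MOM acetals are inert to alkoxide.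

Step 8
Reactants: 15 the benzofuran-2-carboxylic acid of step 7
Product: 16 (2R,3S)-6-(4-bromophenoxy)-3-[5'-bromo-2',6-bis(methoxymethoxy)biphenyl-3-yl]-7-{[2-(trimethylsilyl)ethoxy]methoxy}-2,3-dihydro-1-benzofuran-2-carboxylic acid (cis)
Conditions: [Ir(cod)(SIPHOX)]BArF (2 mol %, ligand enantiomer as required for 2R,3S; SIPHOX = spirobiindane phosphine–oxazoline with like axial and central configurations, BArF = B[3,5-(CF3)2C6H3]4), H2 (50 atm), Et3N (1 equiv), MeOH, 60 °C
Reagents that add atoms: none
Why: Enantioselective hydrogenation of a benzofuran C2=C3 bond, here directed by the C2 carboxylate bound to iridium as in the asymmetric hydrogenation of tetrasubstituted and α-aryloxy acrylic acids, should deliver both hydrogens to one face, which makes the C2 carboxyl and the C3 aryl cis, while the chiral ligand selects the face that gives 2R,3S and the aryl bromides and acetals stay inert.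

Step 9
Reactants: 16 the cis acid of step 8
Product: 17 [(2R,3S)-6-(4-bromophenoxy)-3-[5'-bromo-2',6-bis(methoxymethoxy)biphenyl-3-yl]-7-{[2-(trimethylsilyl)ethoxy]methoxy}-2,3-dihydro-1-benzofuran-2-yl]methanol
Conditions: BH3·SMe2, THF, 0 °C to rt; MeOH then H2O
Reagents that add atoms: none
Why: Borane reduction of a carboxylic acid to the primary alcohol proceeds through an acyloxyborane without enolisation, so the cis C2 center should not epimerise, and aryl bromides and acetals are untouched.

Step 10
Reactants: 17 the alcohol of step 9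
Product: 18 (2R,3S)-6-(4-bromophenoxy)-3-[5'-bromo-2',6-bis(methoxymethoxy)biphenyl-3-yl]-2-(hydroxymethyl)-2,3-dihydro-1-benzofuran-7-ol
Conditions: TBAF, THF–DMPU, 70 °C; NH4Cl (aq)
Reagents that add atoms: none
Why: Fluoride attack at silicon fragments the SEM ether (loss of fluorotrimethylsilane, ethylene and formaldehyde) and should free only the C7 phenol, the MOM ethers being inert to fluoride.

Step 11
Reactants: 18 the C7 phenol of step 10
Product: 19 (2R,3S)-4-bromo-6-(4-bromophenoxy)-3-[5'-bromo-2',6-bis(methoxymethoxy)biphenyl-3-yl]-2-(hydroxymethyl)-2,3-dihydro-1-benzofuran-7-ol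
Conditions: NBS (1.0 equiv), MeCN, −20 to 0 °C
Reagents that add atoms: N-bromosuccinimide, O=C1CCC(=O)N1Br
Why: Electrophilic aromatic bromination should go para to the only free hydroxyl (C4 of the trioxygenated ring A), the strongest director in the molecule, while the other oxygens are ethers and rings C, D and E are less activated.

Step 12
Reactants: 19 the tribromide of step 11
Product: 20 (2R,3S)-4-allyl-6-(4-allylphenoxy)-3-[5'-allyl-2',6-bis(methoxymethoxy)biphenyl-3-yl]-2-(hydroxymethyl)-2,3-dihydro-1-benzofuran-7-ol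
Conditions: allylB(pin) (6 equiv), Pd(OAc)2, SPhos, K3PO4, THF–H2O, 65 °C
Reagents that add atoms: allylboronic acid pinacol ester, C=CCB1OC(C)(C)C(C)(C)O1
Why: Threefold Suzuki–Miyaura allylation of aryl bromides, with an electron-rich biarylphosphine to help oxidative addition at the hindered, phenol-bearing ring A bromide, should install all three allyl groups at once in the presence of the free phenol and alcohol.

Step 13
Reactants: 20 the bis-MOM ether of step 12
Product: 21 magnolignan H, (2R,3S)-4-allyl-6-(4-allylphenoxy)-3-(5'-allyl-2',6-dihydroxybiphenyl-3-yl)-2-(hydroxymethyl)-2,3-dihydro-1-benzofuran-7-ol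
Conditions: HCl (cat.), MeOH, 45 °C
Reagents that add atoms: none
Why: Acid-catalysed acetal exchange with methanol should remove both MOM groups under conditions that leave the allyl groups, the dihydrofuran ether and the non-ionisable C2 and C3 centers unchanged.

**Compound list**

1 | biphenyl-2,2'-diol | Oc1ccccc1-c1ccccc1O | starting material
2 | 5,5'-dibromobiphenyl-2,2'-diol | Oc1ccc(Br)cc1-c1cc(Br)ccc1O | intermediate
3 | 5,5'-dibromo-2,2'-bis(methoxymethoxy)biphenyl | COCOc1ccc(Br)cc1-c1cc(Br)ccc1OCOC | intermediate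
4 | 2,4-difluoro-3-hydroxybenzaldehyde | O=Cc1ccc(F)c(O)c1F | starting material
5 | 2,4-difluoro-3-{[2-(trimethylsilyl)ethoxy]methoxy}benzaldehyde | O=Cc1ccc(F)c(OCOCC[Si](C)(C)C)c1F | intermediate
6 | 4-bromophenol | Oc1ccc(Br)cc1 | starting material
7 | 4-(4-bromophenoxy)-2-fluoro-3-{[2-(trimethylsilyl)ethoxy]methoxy}benzaldehyde | O=Cc1ccc(Oc2ccc(Br)cc2)c(OCOCC[Si](C)(C)C)c1F | intermediate
8 | [5'-bromo-2',6-bis(methoxymethoxy)biphenyl-3-yl]lithium | [Li]c1ccc(OCOC)c(-c2cc(Br)ccc2OCOC)c1 | intermediate (not isolated)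
9 | [4-(4-bromophenoxy)-2-fluoro-3-(SEM-oxy)phenyl][5'-bromo-2',6-bis(methoxymethoxy)biphenyl-3-yl]methanol, racemic | OC(c1ccc(Oc2ccc(Br)cc2)c(OCOCC[Si](C)(C)C)c1F)c1ccc(OCOC)c(-c2cc(Br)ccc2OCOC)c1 | intermediate
10 | [4-(4-bromophenoxy)-2-fluoro-3-(SEM-oxy)phenyl][5'-bromo-2',6-bis(methoxymethoxy)biphenyl-3-yl]methanone | O=C(c1ccc(Oc2ccc(Br)cc2)c(OCOCC[Si](C)(C)C)c1F)c1ccc(OCOC)c(-c2cc(Br)ccc2OCOC)c1 | intermediate
11 | methyl glycolate (methyl 2-hydroxyacetate) | COC(=O)CO | starting material
12 | methyl 2-{[6-aroyl-3-(4-bromophenoxy)-2-(SEM-oxy)phenyl]oxy}acetate (aroyl = 5'-bromo-2',6-bis(methoxymethoxy)biphenyl-3-carbonyl) | COC(=O)COc1c(OCOCC[Si](C)(C)C)c(Oc2ccc(Br)cc2)ccc1C(=O)c1ccc(OCOC)c(-c2cc(Br)ccc2OCOC)c1 | intermediate (not isolated)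
13 | methyl 3-hydroxy-3-aryl-6-(4-bromophenoxy)-7-(SEM-oxy)-2,3-dihydro-1-benzofuran-2-carboxylate, diastereomer mixture | COC(=O)C1Oc2c(OCOCC[Si](C)(C)C)c(Oc3ccc(Br)cc3)ccc2C1(O)c1ccc(OCOC)c(-c2cc(Br)ccc2OCOC)c1 | intermediate (not isolated)
14 | methyl 6-(4-bromophenoxy)-3-[5'-bromo-2',6-bis(methoxymethoxy)biphenyl-3-yl]-7-(SEM-oxy)-1-benzofuran-2-carboxylate | COC(=O)c1oc2c(OCOCC[Si](C)(C)C)c(Oc3ccc(Br)cc3)ccc2c1-c1ccc(OCOC)c(-c2cc(Br)ccc2OCOC)c1 | intermediate (not isolated)
15 | 6-(4-bromophenoxy)-3-[5'-bromo-2',6-bis(methoxymethoxy)biphenyl-3-yl]-7-(SEM-oxy)-1-benzofuran-2-carboxylic acid | OC(=O)c1oc2c(OCOCC[Si](C)(C)C)c(Oc3ccc(Br)cc3)ccc2c1-c1ccc(OCOC)c(-c2cc(Br)ccc2OCOC)c1 | intermediate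
16 | (2R,3S)-6-(4-bromophenoxy)-3-[5'-bromo-2',6-bis(methoxymethoxy)biphenyl-3-yl]-7-(SEM-oxy)-2,3-dihydro-1-benzofuran-2-carboxylic acid, cis | OC(=O)[C@@H]1Oc2c(OCOCC[Si](C)(C)C)c(Oc3ccc(Br)cc3)ccc2[C@@H]1c1ccc(OCOC)c(-c2cc(Br)ccc2OCOC)c1 | intermediate
17 | [(2R,3S)-6-(4-bromophenoxy)-3-[5'-bromo-2',6-bis(methoxymethoxy)biphenyl-3-yl]-7-(SEM-oxy)-2,3-dihydro-1-benzofuran-2-yl]methanol | OC[C@@H]1Oc2c(OCOCC[Si](C)(C)C)c(Oc3ccc(Br)cc3)ccc2[C@@H]1c1ccc(OCOC)c(-c2cc(Br)ccc2OCOC)c1 | intermediate
18 | (2R,3S)-6-(4-bromophenoxy)-3-[5'-bromo-2',6-bis(methoxymethoxy)biphenyl-3-yl]-2-(hydroxymethyl)-2,3-dihydro-1-benzofuran-7-ol | OC[C@@H]1Oc2c(O)c(Oc3ccc(Br)cc3)ccc2[C@@H]1c1ccc(OCOC)c(-c2cc(Br)ccc2OCOC)c1 | intermediate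
19 | (2R,3S)-4-bromo-6-(4-bromophenoxy)-3-[5'-bromo-2',6-bis(methoxymethoxy)biphenyl-3-yl]-2-(hydroxymethyl)-2,3-dihydro-1-benzofuran-7-ol | OC[C@@H]1Oc2c(O)c(Oc3ccc(Br)cc3)cc(Br)c2[C@@H]1c1ccc(OCOC)c(-c2cc(Br)ccc2OCOC)c1 | intermediate
20 | (2R,3S)-4-allyl-6-(4-allylphenoxy)-3-[5'-allyl-2',6-bis(methoxymethoxy)biphenyl-3-yl]-2-(hydroxymethyl)-2,3-dihydro-1-benzofuran-7-ol | OC[C@@H]1Oc2c(O)c(Oc3ccc(CC=C)cc3)cc(CC=C)c2[C@@H]1c1ccc(OCOC)c(-c2cc(CC=C)ccc2OCOC)c1 | intermediate
21 | magnolignan H | C=CCc1ccc(Oc2cc(CC=C)c3c(c2O)O[C@@H](CO)[C@H]3c2ccc(O)c(-c3cc(CC=C)ccc3O)c2)cc1 | target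

**Step count and risks**

Total steps: 13. Longest linear sequence: 11 steps (steps 1, 2 and 5–13 from 1; the branch from 4 through steps 3, 4 and 5–13 is equally long).

Steps most likely to fail:

Step 8. What may go wrong: slow or poorly face-selective delivery of hydrogen to the tetrasubstituted, aryl-shielded C2=C3 bond, or reductive loss of bromine if the conditions must be forced. The fallback sets out from 10 and returns at 18. Ketone 10 is etherified at C7a with 2-(tert-butyldimethylsilyloxy)ethanol (NaH, DMF; SNAr) to give the 2-(2-silyloxyethoxy)benzophenone F1. Hydrazine hydrate in ethanol at 80 °C converts it into the hydrazone F2. MnO2 in CH2Cl2 oxidises this to the diaryldiazomethane F3, which is not isolated. Rh2(S-PTAD)4 (or its mirror image, whichever gives 2R,3S) then effects enantioselective 1,5 C–H insertion of the donor/donor carbene into the OCH2 group, a reaction type known to give cis-2,3-disubstituted dihydrobenzofurans, and delivers the cis silyl ether F4. TBAF in THF–DMPU removes the TBS and the SEM group together and gives 18.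

Step 7. What may go wrong: the glycolate alkoxide is used up by ester exchange and self-condensation faster than it displaces fluoride from the electron-rich ring A, or the tertiary aldol adduct reverts instead of dehydrating. The fallback sets out from 10 and returns at 14. KOH in DMSO–H2O at 90 °C displaces the fluoride to give the 2-hydroxybenzophenone F5. Methyl bromoacetate and K2CO3 in DMF at 90 °C then O-alkylate the phenol and close ring B by aldol condensation (Rap–Stoermer type), so that O1–C2 and not O1–C7a is made in the annulation. Ester 14 is isolated and saponified with LiOH to 15.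

Step 11. What may go wrong: loss of regiocontrol (bromination at C5 or on ring C) or oxidation of the electron-rich phenol to a quinone. The fallback sets out from 18 and returns at 20. O-Allylation (allyl bromide, K2CO3, acetone) gives the C7 allyl ether F6. Heating in N,N-diethylaniline at 190 °C moves the allyl group to C4 by a para-Claisen rearrangement, both ortho positions being blocked by oxygen, and gives the 4-allylphenol F7. Twofold Suzuki–Miyaura allylation of the two remaining bromides under the conditions of step 12 gives 20.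

Further compounds
F1 | step 8 | [2-{2-[(tert-butyldimethylsilyl)oxy]ethoxy}-4-(4-bromophenoxy)-3-(SEM-oxy)phenyl][5'-bromo-2',6-bis(methoxymethoxy)biphenyl-3-yl]methanone | CC(C)(C)[Si](C)(C)OCCOc1c(OCOCC[Si](C)(C)C)c(Oc2ccc(Br)cc2)ccc1C(=O)c1ccc(OCOC)c(-c2cc(Br)ccc2OCOC)c1
F2 | step 8 | hydrazone of F1 | CC(C)(C)[Si](C)(C)OCCOc1c(OCOCC[Si](C)(C)C)c(Oc2ccc(Br)cc2)ccc1C(=NN)c1ccc(OCOC)c(-c2cc(Br)ccc2OCOC)c1
F3 | step 8 | diaryldiazomethane from F2 | CC(C)(C)[Si](C)(C)OCCOc1c(OCOCC[Si](C)(C)C)c(Oc2ccc(Br)cc2)ccc1C(=[N+]=[N-])c1ccc(OCOC)c(-c2cc(Br)ccc2OCOC)c1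
F4 | step 8 | (2R,3S)-2-{[(tert-butyldimethylsilyl)oxy]methyl}-6-(4-bromophenoxy)-3-[5'-bromo-2',6-bis(methoxymethoxy)biphenyl-3-yl]-7-(SEM-oxy)-2,3-dihydro-1-benzofuran | CC(C)(C)[Si](C)(C)OC[C@@H]1Oc2c(OCOCC[Si](C)(C)C)c(Oc3ccc(Br)cc3)ccc2[C@@H]1c1ccc(OCOC)c(-c2cc(Br)ccc2OCOC)c1
F5 | step 7 | [4-(4-bromophenoxy)-2-hydroxy-3-(SEM-oxy)phenyl][5'-bromo-2',6-bis(methoxymethoxy)biphenyl-3-yl]methanone | Oc1c(OCOCC[Si](C)(C)C)c(Oc2ccc(Br)cc2)ccc1C(=O)c1ccc(OCOC)c(-c2cc(Br)ccc2OCOC)c1
F6 | step 11 | [(2R,3S)-7-(allyloxy)-6-(4-bromophenoxy)-3-[5'-bromo-2',6-bis(methoxymethoxy)biphenyl-3-yl]-2,3-dihydro-1-benzofuran-2-yl]methanol | OC[C@@H]1Oc2c(OCC=C)c(Oc3ccc(Br)cc3)ccc2[C@@H]1c1ccc(OCOC)c(-c2cc(Br)ccc2OCOC)c1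
F7 | step 11 | (2R,3S)-4-allyl-6-(4-bromophenoxy)-3-[5'-bromo-2',6-bis(methoxymethoxy)biphenyl-3-yl]-2-(hydroxymethyl)-2,3-dihydro-1-benzofuran-7-ol | OC[C@@H]1Oc2c(O)c(Oc3ccc(Br)cc3)cc(CC=C)c2[C@@H]1c1ccc(OCOC)c(-c2cc(Br)ccc2OCOC)c1
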